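The meeting opened on the time of reading: ash and maple are both read at 40 min, and the question was what stands in each flask then.

| setting | summer | midnight | ash | maple |
|---|---|---|---|---|
| substrate | 0.50 M | 0.50 M | 0.50 M | 0.50 M |
| partner | 1.6 equiv | 2.5 equiv | 1.10 equiv | 1.70 equiv |
| remark | run made earlier | run made earlier |  |  |
| time |  |  | 40 min | 40 min |

| run | time / min | target / % | substrate / % |
|---|---|---|---|
| summer | 2.00 | 47 | 47 |
| summer | 6.00 | 78 | 17 |
| summer | 12.0 | 88 | 5 |
| summer | 15.0 | 94 | 3 |
| summer | 25.0 | 94 | 0 |
| summer | 30.0 | 92 | 0 |
| summer | 40.0 | 96 | 1 |
| midnight | 3.00 | 77 | 20 |
| midnight | 5.00 | 86 | 6 |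
| midnight | 8.00 | 95 | 4 |
| midnight | 12.0 | 97 | 0 |
| midnight | 15.0 | 95 | 0 |
| midnight | 25.0 | 97 | 0 |
| midnight | 40.0 | 95 | 0 |

(readings scatter by 1.5 percentage points)

- which of the two there is more of at the end, ash (side product B / target)
- which of the two there is more of at the end, maple (side product B / target)
- how much target is there at the end, in percent of the substrate charged: ash
- how much target is there at the end, in percent of the substrate charged: maple

The kineticist proposed one rate, first order in substrate and in partner, with one partner used per substrate. She wrote s for the substrate left and p for the partner left, both as fractions of the substrate charged. With r the equivalents and K the rate constant on this scale, p = s + r − 1, and the integrated law is ln(p/(r·s)) = (r − 1)·K·t. Summer at 6.00 min gave K = 0.289 min⁻¹, and midnight at 3.00 min gave 0.272 min⁻¹. She kept the summer value. Substrate is the limiting reagent in the charge, and she put s at 4.01% in ash and 0.0126% in maple.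

The analyst turned to the missing material. The mean of the last 3 target readings falls short of the charge by 6.00% in summer and 4.33% in midnight. She asked whether part of this loss needs no partner. A loss first order in substrate and free of partner follows the time-integral of s. The kineticist answered that this integral has a closed form, ln(r/p)/K, and called it the exposure. It comes to 3.39 min for summer and 1.77 min for midnight. So the loss, drawn as a line against exposure through these two runs, has a slope of 0.0103 min⁻¹ and a base of 2.52%. The analyst warned that the gap of 1.7 percentage points stands beside a scatter of 1.5 points on one reading, so this slope is a weak reading.

The meeting committed to target = 1 − s − base − slope × exposure. Ash has an exposure, the time-integral of the substrate fraction left, of 7.13 min, which gives 86.2%. Maple has 3.07 min, which gives 94.3%. Reckoned target is more than the whole reckoned loss in ash and in maple.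

The forecast gave 89% for ash, higher than the meeting's figure, and 94.5% for maple, with the words “Target dominates in both.”

Ash gives 87.5% of target against 6.73% of side product B, and maple gives 93.8% against 3.15%.

    substrate + partner → target (k = 0.526 L mol⁻¹ min⁻¹)
    substrate + partner → side product A (k = 0.0168 L mol⁻¹ min⁻¹)
    partner → decomposed reagent (k = 0.00437 min⁻¹)
    substrate → side product B (k = 0.00992 min⁻¹)

In ash, the step from substrate to side product B has a half-life of 69.9 min, longer than the 2.4 min of the step to target with the charges as they stand at the start. Its constant times the exposure gives 7.07% of side product B for ash and 3.04% for maple.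

The numbers in the tables are simulated with constants of no real substance.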